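**Plan**
1. Retrosynthesis: the ester C–O bond at C10 is cut first (triol lactone 13 + guaiane acid 38). In 13 the bonds C4–C5, C9–C1 and C1–O2 are cut together, leaving cyclopentene diol 9, 2-bromoallyl alcohol 10 and CO 11.
2. Enabling feature: the six-membered lactone ring (C1, O2, C3, C4, C5, C9) shares the C5–C9 bond with the cyclopentane in a cis fusion, and C9 is flanked by the fully substituted carbinol carbon C8. Once a vinyl group is on C5, palladium on C9 finds no syn β-hydrogen and persists long enough to insert CO.
3. Forward, lactone half: cyclopentenone supplies the five-membered ring; Baylis–Hillman hydroxymethylation, silylation, CBS reduction, directed epoxidation and selenoxide transposition give 9; the palladium cascade then closes the lactone ring.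
4. Acid half: cut C10–C14 (carbonylation of a vinyl triflate) and C8–C9 (Claisen ring expansion). The five-membered ring comes from (R)-pulegone by Favorskii contraction, the seven-membered ring from a methylene-vinyl-tetrahydrofuran, and the diene is conjugated last.
5. Stereochemistry: C7 from CBS reduction, C8 from hydroxyl-directed epoxidation, C5 and C9 from syn carbopalladation on the face of the two hydroxyls; in the acid, C4 from (R)-pulegone and C1/C5 from hydrogenation anti to the C4 methyl.
6. The halves are joined by acylation of the primary C10 hydroxyl of 13.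

Key step: step 6

Remark: iridoid numbering (C1–C11, O2) is used for the lactone half and guaiane numbering (C1–C15) for the acid half; 2-bromo-3-methylbut-1-ene is not taken to be on sale, so its lithium reagent is made by a Shapiro reaction (steps 14 and 15).

Step 1
Reactants: 1 cyclopent-2-en-1-one, 2 formaldehyde
Product: 3 2-(hydroxymethyl)cyclopent-2-en-1-one
Conditions: aq. CH2O (37%), PBu3 (10 mol %), CHCl3/MeOH, rt
Reagents that add atoms: none
Why: Morita–Baylis–Hillman reaction: the phosphine adds to the enone, the phosphonium enolate takes up formaldehyde at C2 and loss of the phosphine restores the enone, so only the α-carbon is hydroxymethylated and no stereocenter arises.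

Step 2
Reactants: 3 2-(hydroxymethyl)cyclopent-2-en-1-one
Product: 4 2-[(tert-butyldimethylsilyloxy)methyl]cyclopent-2-en-1-one
Conditions: TBSCl, imidazole, CH2Cl2, 0 °C to rt
Reagents that add atoms: tert-butyldimethylsilyl chloride, CC(C)(C)[Si](C)(C)Cl
Why: Silylation of a primary allylic alcohol with a silyl chloride and imidazole is routine, and the bulky silyl ether will later shield the lower face of the ring and keep this oxygen away from palladium.

Step 3
Reactants: 4 2-[(tert-butyldimethylsilyloxy)methyl]cyclopent-2-en-1-one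
Product: 5 (S)-2-[(tert-butyldimethylsilyloxy)methyl]cyclopent-2-en-1-ol
Conditions: (R)-1-methyl-3,3-diphenyltetrahydro-1H,3H-pyrrolo[1,2-c][1,3,2]oxazaborole (15 mol %), BH3·SMe2, THF, −20 °C; then MeOH
Reagents that add atoms: none
Why: Corey–Bakshi–Shibata reduction should give clean 1,2-reduction, the oxazaborolidine–borane complex binding the ketone with the substituted alkene carbon as the large group and delivering hydride to the face that leads to the (S)-carbinol, which becomes C7.

Step 4
Reactants: 5 (S)-2-[(tert-butyldimethylsilyloxy)methyl]cyclopent-2-en-1-ol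
Product: 6 (1S,2S,5R)-1-[(tert-butyldimethylsilyloxy)methyl]-6-oxabicyclo[3.1.0]hexan-2-ol
Conditions: VO(acac)2 (3 mol %), t-BuOOH, CH2Cl2, 0 °C to rt
Reagents that add atoms: tert-butyl hydroperoxide, CC(C)(C)OO
Why: Hydroxyl-directed epoxidation of a cyclic allylic alcohol: the vanadium-bound tert-butyl peroxide is delivered from the face of the C7 hydroxyl, so the epoxide oxygen, the later C8 hydroxyl, should end up cis to it.

Step 5
Reactants: 6 (1S,2S,5R)-1-[(tert-butyldimethylsilyloxy)methyl]-6-oxabicyclo[3.1.0]hexan-2-ol
Product: 9 (1S,5S)-1-[(tert-butyldimethylsilyloxy)methyl]cyclopent-2-ene-1,5-diol, via hydroxy selenide 7 (not isolated), via selenoxide 8 (not isolated)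
Conditions: (PhSe)2, NaBH4, EtOH, 70 °C; then THF, 30% H2O2, 0 °C to rt
Reagents that add atoms: none
Why: Sharpless epoxide-to-allylic-alcohol transposition: phenylselenide opens the epoxide by SN2 attack at the less hindered C9 with inversion, H2O2 gives the selenoxide and its syn elimination can only run toward C5 because C8 bears no hydrogen, so the C5=C9 alkene forms while the cis relation of the C7 and C8 hydroxyls is kept.

Step 6
Reactants: 9 (1S,5S)-1-[(tert-butyldimethylsilyloxy)methyl]cyclopent-2-ene-1,5-diol, 10 2-bromoprop-2-en-1-ol, 11 carbon monoxide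
Product: 12 (4aR,6S,7S,7aR)-7-[(tert-butyldimethylsilyloxy)methyl]-6,7-dihydroxy-4-methylidenehexahydrocyclopenta[c]pyran-1(3H)-one
Conditions: Pd(OAc)2 (10 mol %), PPh3 (20 mol %), Ag2CO3 (1.2 equiv), 10 (2 equiv), CO/N2 (1:9, 1 atm), MeCN, 60 °C
Reagents that add atoms: none
Why: Proposed new method: zerovalent palladium inserts into the C–Br bond of 10, silver carbonate removes bromide, and the cationic vinylpalladium, held by the two cis hydroxyls of 9 on their own face, adds syn across C5=C9 with the vinyl carbon C4 going to C5 and palladium to C9; because C8 is fully substituted and H-5 is anti, the alkylpalladium cannot lose a β-hydrogen and inserts CO with retention (C9–C1), after which the allylic hydroxyl attacks the acylpalladium (C1–O2) and zerovalent palladium is released. The closest known reactions are Heck carbopalladation–CO insertion–alcoholysis cascades on norbornene-type alkenes, intramolecular cyclic carbopalladation ending in carbonylative lactonisation, and hydroxyl-directed Heck arylations of cyclopent-3-enols; an intermolecular version on an unstrained cyclopentene is not known. The δ-lactone ring closes by 6-exo-trig acyl substitution of the primary allylic hydroxyl at the acylpalladium carbon. C5 and C9 are both set in the syn carbopalladation, the face being fixed by hydroxyl coordination and by the CH2OTBS group on the opposite face, and retentive CO insertion then makes the ring fusion cis. The step needs alkene insertion to precede CO insertion (low CO partial pressure, cationic palladium, excess 10), C4 to bond to C5 rather than C9 (C9 is neopentyl, next to C8), and capture of the acyl group by the primary hydroxyl rather than the cis C7 hydroxyl (a fused six-membered ring against a strained bridged γ-lactone).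

Step 7
Reactants: 12 (4aR,6S,7S,7aR)-7-[(tert-butyldimethylsilyloxy)methyl]-6,7-dihydroxy-4-methylidenehexahydrocyclopenta[c]pyran-1(3H)-one
Product: 13 (4aR,6S,7S,7aR)-6,7-dihydroxy-7-(hydroxymethyl)-4-methylidenehexahydrocyclopenta[c]pyran-1(3H)-one
Conditions: HF·pyridine, pyridine, THF, 0 °C to rt
Reagents that add atoms: none
Why: Fluoride-mediated cleavage of the primary silyl ether (silyl ether deprotection) under buffered HF·pyridine should leave the lactone, the exocyclic alkene and the two other hydroxyls untouched.

Step 8
Reactants: 14 (R)-(+)-pulegone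
Product: 16 methyl (5R)-5-methyl-2-(propan-2-ylidene)cyclopentane-1-carboxylate, via pulegone dibromide 15 (not isolated)
Conditions: Br2, NaHCO3, Et2O, −10 °C; then NaOMe, MeOH, reflux
Reagents that add atoms: sodium methoxide, [Na+].[O-]C
Why: Bromine adds across the enone double bond and the Favorskii rearrangement of the resulting α-bromo ketone (enolate at C6, cyclopropanone, opening by methoxide, loss of HBr) contracts the ring to the cyclopentane ester, the methyl-bearing stereocenter of pulegone (later C4) taking no part.

Step 9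
Reactants: 16 methyl (5R)-5-methyl-2-(propan-2-ylidene)cyclopentane-1-carboxylate
Product: 18 methyl (2R)-2-methyl-5-oxocyclopentane-1-carboxylate, via ozonide 17 (not isolated)
Conditions: O3, CH2Cl2, −78 °C; then Me2S, −78 °C to rt
Reagents that add atoms: ozone, [O-][O+]=O
Why: Ozonolysis of the tetrasubstituted alkene followed by reductive work-up of the ozonide should give the β-keto ester and acetone, the epimerisable carbon between the two carbonyls becoming planar in the next step.

Step 10
Reactants: 18 methyl (2R)-2-methyl-5-oxocyclopentane-1-carboxylate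
Product: 19 methyl (5R)-5-methyl-2-(trifluoromethylsulfonyloxy)cyclopent-1-ene-1-carboxylate
Conditions: Tf2O, i-Pr2NEt, CH2Cl2, −78 °C
Reagents that add atoms: trifluoromethanesulfonic anhydride, O=S(=O)(OS(=O)(=O)C(F)(F)F)C(F)(F)F
Why: O-sulfonylation of the enol form of a cyclic β-keto ester with Tf2O and a hindered amine gives the vinyl triflate regiospecifically between C1 and C5.

Step 11
Reactants: 19 methyl (5R)-5-methyl-2-(trifluoromethylsulfonyloxy)cyclopent-1-ene-1-carboxylate, 20 (tributylstannyl)methanol
Product: 22 (6R)-6-methyl-3,4,5,6-tetrahydro-1H-cyclopenta[c]furan-1-one, via hydroxymethyl ester 21 (not isolated)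
Conditions: Pd(PPh3)4 (5 mol %), LiCl, 1,4-dioxane, 100 °C; then TsOH (cat.), rt
Reagents that add atoms: none
Why: Stille cross-coupling of a vinyl triflate with (tributylstannyl)methanol (LiCl-assisted transmetallation) puts the hydroxymethyl carbon C10 on C1, and the cis-placed hydroxymethyl and ester groups then close to the fused butenolide.

Step 12
Reactants: 22 (6R)-6-methyl-3,4,5,6-tetrahydro-1H-cyclopenta[c]furan-1-one
Product: 23 (3aS,6R,6aR)-6-methylhexahydro-1H-cyclopenta[c]furan-1-one
Conditions: H2 (50 atm), 5% Rh/Al2O3, EtOAc, rt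
Reagents that add atoms: none
Why: Heterogeneous hydrogenation should add both hydrogens to the flat tetrasubstituted butenolide alkene from the face opposite the C4 methyl group, which sets C1 and C5 with H-1, H-4 and H-5 all cis, and Rh is chosen because it is less prone than Pd to cleave the allylic C–O bond.

Step 13
Reactants: 23 (3aS,6R,6aR)-6-methylhexahydro-1H-cyclopenta[c]furan-1-one
Product: 24 (3aS,6R,6aR)-6-methylhexahydro-1H-cyclopenta[c]furan-1-ol
Conditions: i-Bu2AlH, CH2Cl2, −78 °C
Reagents that add atoms: none
Why: Partial reduction of a γ-lactone with i-Bu2AlH at −78 °C stops at the lactol, which stores the all-cis C6 aldehyde in a form that cannot epimerise at C5.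

Step 14
Reactants: 25 3-methylbutan-2-one, 26 2,4,6-triisopropylbenzenesulfonohydrazide
Product: 27 3-methylbutan-2-one 2,4,6-triisopropylbenzenesulfonylhydrazone
Conditions: MeOH, HCl (cat.), rt
Reagents that add atoms: none
Why: Acid-catalysed condensation of a ketone with an arenesulfonyl hydrazide gives the trisylhydrazone needed for the Shapiro reaction.

Step 15
Reactants: 24 (3aS,6R,6aR)-6-methylhexahydro-1H-cyclopenta[c]furan-1-ol, 27 3-methylbutan-2-one 2,4,6-triisopropylbenzenesulfonylhydrazone
Product: 29 [(1S,2R,3R)-2-(1-hydroxy-3-methyl-2-methylidenebutyl)-3-methylcyclopentyl]methanol, via 3-methylbut-1-en-2-yllithium 28 (not isolated)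
Conditions: 27 (3 equiv), n-BuLi (6 equiv), THF, −78 to 0 °C; then 24, −78 °C to rt
Reagents that add atoms: none
Why: Shapiro reaction: double deprotonation (N–H and the methyl group), loss of the sulfinate and of N2 give the 1-isopropylvinyllithium, which first deprotonates the lactol and then adds to its open hydroxy aldehyde form; the new carbinol center C6 is not controlled and is removed in step 18.

Step 16
Reactants: 29 [(1S,2R,3R)-2-(1-hydroxy-3-methyl-2-methylidenebutyl)-3-methylcyclopentyl]methanol
Product: 31 (3aR,4R,6aS)-4-methyl-3-(3-methylbut-1-en-2-yl)hexahydro-1H-cyclopenta[c]furan-1-one, via lactol 30 (not isolated)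
Conditions: (2,2,6,6-tetramethylpiperidin-1-yl)oxyl (20 mol %), PhI(OAc)2, CH2Cl2, rt
Reagents that add atoms: none
Why: Oxoammonium oxidation (TEMPO with PhI(OAc)2) takes the primary alcohol first, the aldehyde is caught by the secondary hydroxyl as a lactol and a second oxidation gives the γ-lactone whose carbonyl carbon is C10.

Step 17
Reactants: 31 (3aR,4R,6aS)-4-methyl-3-(3-methylbut-1-en-2-yl)hexahydro-1H-cyclopenta[c]furan-1-one
Product: 32 (3aR,4R,6aS)-4-methyl-1-methylidene-3-(3-methylbut-1-en-2-yl)hexahydro-1H-cyclopenta[c]furan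
Conditions: Cp2TiMe2, toluene, 70 °C, dark
Reagents that add atoms: dimethyltitanocene, C[Ti](C)(C1C=CC=C1)C1C=CC=C1
Why: Petasis methylenation (Cp2Ti=CH2 formed by loss of methane from Cp2TiMe2) turns the lactone carbonyl into the exocyclic enol ether under non-acidic conditions and adds the carbon that becomes C9.

Step 18
Reactants: 32 (3aR,4R,6aS)-4-methyl-1-methylidene-3-(3-methylbut-1-en-2-yl)hexahydro-1H-cyclopenta[c]furan
Product: 33 (1S,4R,5S)-14-norguai-6-en-10-one
Conditions: xylene, Et3N (trace), 180 °C, sealed tube
Reagents that add atoms: none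
Why: Claisen rearrangement of the 2-methylene-5-vinyltetrahydrofuran ([3,3] shift through a boat-like oxygen-bridged transition state) forms the C8–C9 bond, breaks the C6–O bond and gives the cycloheptenone, C1 and C5 staying untouched and both C6 epimers converging because C6 becomes sp2.

Step 19
Reactants: 33 (1S,4R,5S)-14-norguai-6-en-10-one
Product: 35 (1S,4R,5S)-14-norguaia-6,9-dien-10-yl trifluoromethanesulfonate, via potassium enolate 34 (not isolated)
Conditions: KN(SiMe3)2, THF, −78 °C; then PhNTf2
Reagents that add atoms: N-phenylbis(trifluoromethanesulfonimide), O=S(=O)(N(c1ccccc1)S(=O)(=O)C(F)(F)F)C(F)(F)F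
Why: Kinetic deprotonation with the hindered amide base should occur at the C9 methylene and not at the ring-fusion methine C1, and O-sulfonylation of the enolate with PhNTf2 gives the vinyl triflate without touching C1.

Step 20
Reactants: 35 (1S,4R,5S)-14-norguaia-6,9-dien-10-yl trifluoromethanesulfonate, 11 carbon monoxide
Product: 36 methyl (1S,4R,5S)-guaia-6,9-dien-14-oate
Conditions: Pd(OAc)2 (5 mol %), PPh3, Et3N, CO (1 atm), MeOH/DMF, 60 °C
Reagents that add atoms: methanol, CO
Why: Palladium-catalysed methoxycarbonylation of a vinyl triflate (oxidative addition, CO insertion, methanolysis of the acylpalladium) installs C14 on C10.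

Step 21
Reactants: 36 methyl (1S,4R,5S)-guaia-6,9-dien-14-oate
Product: 38 (1S,4R,5R)-guaia-7,9-dien-14-oic acid, via conjugated methyl ester 37 (not isolated)
Conditions: NaOMe, MeOH, 60 °C; then aq. NaOH, 60 °C; then 1 M HCl
Reagents that add atoms: sodium hydroxide, [Na+].[OH-]
Why: Base-mediated conjugation of a skipped dienoate: methoxide removes the doubly allylic γ-hydrogen at C8, the extended enolate is reprotonated at C6 to give the more stable fully conjugated 2,4-dienoate, and saponification then frees the acid, C1 and C5 lying outside the enolate and keeping their configuration.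

Step 22
Reactants: 13 (4aR,6S,7S,7aR)-6,7-dihydroxy-7-(hydroxymethyl)-4-methylidenehexahydrocyclopenta[c]pyran-1(3H)-one, 38 (1S,4R,5R)-guaia-7,9-dien-14-oic acid
Product: 40 nardostachysin, via mixed anhydride 39 (not isolated)
Conditions: 2,4,6-trichlorobenzoyl chloride, Et3N, THF, rt; then 13, 4-(dimethylamino)pyridine, toluene, rt
Reagents that add atoms: none
Why: Yamaguchi esterification: the mixed anhydride acylates 4-(dimethylamino)pyridine and the acylpyridinium should be taken up by the primary C10 hydroxyl in preference to the hindered secondary C7 and the tertiary C8 hydroxyl, no stereocenter being touched.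

**Compound list**
1 | cyclopent-2-en-1-one | O=C1C=CCC1 | starting material
2 | formaldehyde | C=O | starting material
3 | 2-(hydroxymethyl)cyclopent-2-en-1-one | O=C1CCC=C1CO | intermediate
4 | 2-[(tert-butyldimethylsilyloxy)methyl]cyclopent-2-en-1-one | O=C1CCC=C1CO[Si](C)(C)C(C)(C)C | intermediate
5 | (S)-2-[(tert-butyldimethylsilyloxy)methyl]cyclopent-2-en-1-ol | O[C@H]1CCC=C1CO[Si](C)(C)C(C)(C)C | intermediate
6 | (1S,2S,5R)-1-[(tert-butyldimethylsilyloxy)methyl]-6-oxabicyclo[3.1.0]hexan-2-ol | O[C@H]1CC[C@H]2O[C@@]12CO[Si](C)(C)C(C)(C)C | intermediate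
7 | hydroxy selenide (PhSe on C9 trans to the C8 hydroxyl) | O[C@H]1CC[C@H]([Se]c2ccccc2)[C@]1(O)CO[Si](C)(C)C(C)(C)C | intermediate
8 | selenoxide of 7 | O[C@H]1CC[C@H]([Se](=O)c2ccccc2)[C@]1(O)CO[Si](C)(C)C(C)(C)C | intermediate
9 | (1S,5S)-1-[(tert-butyldimethylsilyloxy)methyl]cyclopent-2-ene-1,5-diol | C1=CC[C@H](O)[C@@]1(O)CO[Si](C)(C)C(C)(C)C | intermediate
10 | 2-bromoprop-2-en-1-ol | C=C(Br)CO | starting material
11 | carbon monoxide | [C-]#[O+] | starting material
12 | (4aR,6S,7S,7aR)-7-[(tert-butyldimethylsilyloxy)methyl]-6,7-dihydroxy-4-methylidenehexahydrocyclopenta[c]pyran-1(3H)-one | C=C1COC(=O)[C@@H]2[C@H]1C[C@H](O)[C@@]2(O)CO[Si](C)(C)C(C)(C)C | intermediate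
13 | (4aR,6S,7S,7aR)-6,7-dihydroxy-7-(hydroxymethyl)-4-methylidenehexahydrocyclopenta[c]pyran-1(3H)-one | C=C1COC(=O)[C@@H]2[C@H]1C[C@H](O)[C@@]2(O)CO | intermediate
14 | (R)-(+)-pulegone | C[C@@H]1CCC(=C(C)C)C(=O)C1 | starting material
15 | pulegone dibromide | C[C@@H]1CCC(Br)(C(C)(C)Br)C(=O)C1 | intermediate
16 | methyl (5R)-5-methyl-2-(propan-2-ylidene)cyclopentane-1-carboxylate (C1 epimers) | C[C@@H]1CCC(=C(C)C)C1C(=O)OC | intermediate
17 | ozonide of 16 | C[C@@H]1CCC2(OOC(C)(C)O2)C1C(=O)OC | intermediate
18 | methyl (2R)-2-methyl-5-oxocyclopentane-1-carboxylate | C[C@@H]1CCC(=O)C1C(=O)OC | intermediate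
19 | methyl (5R)-5-methyl-2-(trifluoromethylsulfonyloxy)cyclopent-1-ene-1-carboxylate | C[C@@H]1CCC(OS(=O)(=O)C(F)(F)F)=C1C(=O)OC | intermediate
20 | (tributylstannyl)methanol | OC[Sn](CCCC)(CCCC)CCCC | starting material
21 | methyl (5R)-2-(hydroxymethyl)-5-methylcyclopent-1-ene-1-carboxylate | C[C@@H]1CCC(CO)=C1C(=O)OC | intermediate
22 | (6R)-6-methyl-3,4,5,6-tetrahydro-1H-cyclopenta[c]furan-1-one | C[C@@H]1CCC2=C1C(=O)OC2 | intermediate
23 | (3aS,6R,6aR)-6-methylhexahydro-1H-cyclopenta[c]furan-1-one | C[C@@H]1CC[C@@H]2COC(=O)[C@H]12 | intermediate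
24 | (3aS,6R,6aR)-6-methylhexahydro-1H-cyclopenta[c]furan-1-ol (anomers) | C[C@@H]1CC[C@@H]2COC(O)[C@H]12 | intermediate
25 | 3-methylbutan-2-one | CC(=O)C(C)C | starting material
26 | 2,4,6-triisopropylbenzenesulfonohydrazide | NNS(=O)(=O)c1c(C(C)C)cc(C(C)C)cc1C(C)C | starting material
27 | 3-methylbutan-2-one 2,4,6-triisopropylbenzenesulfonylhydrazone | CC(C)C(C)=NNS(=O)(=O)c1c(C(C)C)cc(C(C)C)cc1C(C)C | intermediate
28 | 3-methylbut-1-en-2-yllithium | [Li]C(=C)C(C)C | intermediate
29 | [(1S,2R,3R)-2-(1-hydroxy-3-methyl-2-methylidenebutyl)-3-methylcyclopentyl]methanol (carbinol epimers) | C[C@@H]1CC[C@H](CO)[C@@H]1C(O)C(=C)C(C)C | intermediate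
30 | lactol of 31 (C10 hemiacetal) | C[C@@H]1CC[C@@H]2C(O)OC(C(=C)C(C)C)[C@H]12 | intermediate
31 | (3aR,4R,6aS)-4-methyl-3-(3-methylbut-1-en-2-yl)hexahydro-1H-cyclopenta[c]furan-1-one (C3 epimers) | C[C@@H]1CC[C@@H]2C(=O)OC(C(=C)C(C)C)[C@H]12 | intermediate
32 | (3aR,4R,6aS)-4-methyl-1-methylidene-3-(3-methylbut-1-en-2-yl)hexahydro-1H-cyclopenta[c]furan | C[C@@H]1CC[C@@H]2C(=C)OC(C(=C)C(C)C)[C@H]12 | intermediate
33 | (1S,4R,5S)-14-norguai-6-en-10-one (cis-fused) | C[C@@H]1CC[C@@H]2C(=O)CCC(C(C)C)=C[C@H]12 | intermediate
34 | potassium enolate of 33 (C9=C10) | C[C@@H]1CC[C@@H]2C([O-])=CCC(C(C)C)=C[C@H]12.[K+] | intermediate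
35 | (1S,4R,5S)-14-norguaia-6,9-dien-10-yl trifluoromethanesulfonate | C[C@@H]1CC[C@@H]2C(OS(=O)(=O)C(F)(F)F)=CCC(C(C)C)=C[C@H]12 | intermediate
36 | methyl (1S,4R,5S)-guaia-6,9-dien-14-oate | C[C@@H]1CC[C@@H]2C(C(=O)OC)=CCC(C(C)C)=C[C@H]12 | intermediate
37 | methyl (1S,4R,5R)-guaia-7,9-dien-14-oate | C[C@@H]1CC[C@@H]2C(C(=O)OC)=CC=C(C(C)C)C[C@H]12 | intermediate
38 | (1S,4R,5R)-guaia-7,9-dien-14-oic acid | C[C@@H]1CC[C@@H]2C(C(=O)O)=CC=C(C(C)C)C[C@H]12 | intermediate
39 | mixed anhydride of 38 with 2,4,6-trichlorobenzoic acid | C[C@@H]1CC[C@@H]2C(C(=O)OC(=O)c3c(Cl)cc(Cl)cc3Cl)=CC=C(C(C)C)C[C@H]12 | intermediate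
40 | nardostachysin | C=C1COC(=O)[C@@H]2[C@H]1C[C@H](O)[C@@]2(O)COC(=O)C1=CC=C(C(C)C)C[C@@H]2[C@H](C)CC[C@H]12 | target

**Step count**
Total: 22 steps. Longest linear sequence: 14 steps (steps 8–13 and 15–22, from (R)-pulegone).

**Steps most likely to fail**

Step 6. CO may insert into the vinylpalladium before the cyclopentene does, giving acrylate-type products. The C9 alkylpalladium may lose the cis C8 hydroxyl by β-hydroxide elimination. Carbopalladation may also take place on the lower face. The fallback uses known chemistry and makes the alkene insertion intramolecular through an ester tether; it sets out from 9 and comes back at 12. Steglich esterification of the secondary C7 hydroxyl with 2-bromoacrylic acid (DCC, 4-(dimethylamino)pyridine) gives the 2-bromoacrylate F1. An intramolecular Heck reaction ending in carbonylative esterification (Pd(OAc)2, PPh3, Et3N, CO, MeOH) should close a six-membered ring from the acrylate carbon onto C5 on the face of O-7 and turn the C9 alkylpalladium into a methyl ester, giving the bridged α-methylene lactone ester F2. i-Bu2AlH at −78 °C should reduce the strained lactone before the hindered ester, giving the lactol F3. NaBH4/CeCl3·7H2O reduces its open enal form to the hydroxy ester F4, which lactonises onto the C9 ester (C1–O2) with loss of methanol to give 12.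

Step 18. The exocyclic enol ether may isomerise into the ring or hydrolyse on traces of acid before it rearranges, and the C6 epimer with the vinyl group on the concave face may rearrange slowly. The fallback generates the enol ether under basic conditions from an alkynol and lets it rearrange in the same pot; it sets out from 31 and comes back at 33. i-Bu2AlH gives lactol 30, which is isolated this time. Dimethyl (1-diazo-2-oxopropyl)phosphonate with K2CO3 in MeOH (Seyferth–Gilbert homologation, Ohira–Bestmann variant) converts the masked C10 aldehyde into a terminal alkyne, giving the alkynol F5. Catalytic MeLi in phenetole at 200 °C should bring about 5-exo-dig addition of the alkoxide to the alkyne and Claisen rearrangement of the resulting 32, giving 33.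

Step 22. Acylation may also occur at the C7 hydroxyl, the acyl group may migrate from O-10 to O-7, and base may open or translactonise the δ-lactone while the free triol is esterified. The fallback changes the protecting-group plan instead of relying on chemoselectivity; it sets out from 12 and comes back at 40. 2,2-Dimethoxypropane with pyridinium p-toluenesulfonate gives the acetonide F6. HF·pyridine removes the silyl group to give the primary alcohol F7. Yamaguchi esterification with 38 (through 39) gives the ester acetonide F8, and aqueous acetic acid removes the acetonide to give 40.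

**Further compounds**
F1 | step 6 | C7 2-bromoacrylate of diol 9 | C1=CC[C@H](OC(=O)C(Br)=C)[C@@]1(O)CO[Si](C)(C)C(C)(C)C
F2 | step 6 | bridged α-methylene lactone (O7–C3) with methyl ester on C9 | COC(=O)[C@@H]1[C@H]2C[C@H](OC(=O)C2=C)[C@@]1(O)CO[Si](C)(C)C(C)(C)C
F3 | step 6 | lactol of F2 | COC(=O)[C@@H]1[C@H]2C[C@H](OC(O)C2=C)[C@@]1(O)CO[Si](C)(C)C(C)(C)C
F4 | step 6 | methyl ester with free allylic alcohol at C3 | COC(=O)[C@@H]1[C@H](C(=C)CO)C[C@H](O)[C@@]1(O)CO[Si](C)(C)C(C)(C)C
F5 | step 18 | alkynol (ethynyl on C1, vinyl carbinol on C5) | C[C@@H]1CC[C@H](C#C)[C@@H]1C(O)C(=C)C(C)C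
F6 | step 22 | 7,8-O-isopropylidene derivative of 12 | C=C1COC(=O)[C@@H]2[C@H]1C[C@@H]3OC(C)(C)O[C@]23CO[Si](C)(C)C(C)(C)C
F7 | step 22 | 7,8-O-isopropylidene derivative of 13 | C=C1COC(=O)[C@@H]2[C@H]1C[C@@H]3OC(C)(C)O[C@]23CO
F8 | step 22 | 7,8-O-isopropylidene derivative of nardostachysin | C=C1COC(=O)[C@@H]2[C@H]1C[C@@H]3OC(C)(C)O[C@]23COC(=O)C1=CC=C(C(C)C)C[C@@H]2[C@H](C)CC[C@H]12
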